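**Retrosynthetic overview**

1. Target ⇒ cut the C11′=C12′ double bond into a C25 ε-apo-12′-aldehyde and a ψ-C15 tertiary allyl carbonate. The aldehyde carbon is used with reversed polarity, as its N-tosylhydrazone/diazo form, and joined to the electrophilic allyl terminus under zerovalent palladium, so the C=C bond forms directly.
2. C25 aldehyde ⇒ cut C11=C12 (Wittig): ε-C15 phosphonium salt + symmetrical C10 trienedial (mono-olefination); the salt ⇒ (R)-α-ionone + vinyl Grignard (C9–C10).
3. ψ-C15 carbonate ⇒ (3E,5E)-pseudoionone + vinyl Grignard (C9′–C10′), with the alkoxide trapped by methyl chloroformate.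
4. Rings: none is formed. The single ε-end ring and its C6 (R) centre are bought in (R)-α-ionone and carried through unchanged.

Assumption: (R)-(+)-α-ionone and (3E,5E)-pseudoionone are bought as the single isomers named, with purity checked by chiral GC and NMR before use.
Positions are given in carotenoid numbering (C6 = ring stereocentre; primed numbers = ψ half).

**Route**

Step 1
Reactants: 1 (R)-α-ionone
Product: 2 (4E)-3-methyl-5-[(1R)-2,6,6-trimethylcyclohex-2-en-1-yl]penta-1,4-dien-3-ol (vinyl-α-ionol; both C3 epimers)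
Conditions: CH2=CHMgBr (1.3 equiv), THF, −20 → 0 °C; then aq. NH4Cl
Reagents that add atoms: vinylmagnesium bromide, C=C[Mg]Br
Why: 1,2-Grignard addition to the enone carbonyl is fast at low temperature and installs C10–C11; the new carbinol centre is formed as a mixture that is erased in step 2, and C6 is untouched.

Step 2
Reactants: 2 vinyl-α-ionol
Product: 3 [(2E,4E)-3-methyl-5-[(1R)-2,6,6-trimethylcyclohex-2-en-1-yl]penta-2,4-dien-1-yl]triphenylphosphonium bromide
Conditions: PPh3·HBr (1.05 equiv), MeOH, 0 °C → rt, 20 h; crystallise (EtOAc)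
Reagents that add atoms: triphenylphosphine hydrobromide, [Br-].[PH+](c1ccccc1)(c1ccccc1)c1ccccc1
Why: SN1-type ionisation of the tertiary bis-allylic alcohol gives a pentadienyl cation that PPh3 captures at the unhindered terminus C11 (allylic transposition, the classical C15 Wittig-salt formation), giving mainly the 9E salt without touching C6.

Step 3
Reactants: 3 ε-C15 phosphonium bromide; 4 (2E,4E,6E)-2,7-dimethylocta-2,4,6-trienedial
Product: 6 (2E,4E,6E,8E,10E,12E)-2,7,11-trimethyl-13-[(1R)-2,6,6-trimethylcyclohex-2-en-1-yl]trideca-2,4,6,8,10,12-hexaenal (C25 aldehyde; 12′-apo-ε-caroten-12′-al), via phosphorus ylide 5 (not isolated)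
Conditions: NaOMe (1.1 equiv), CH2Cl2/MeOH, 0 °C, slow addition of 3 to 4 (3 equiv); then I2 (1 mol%), hexane, rt, daylight
Reagents that add atoms: none
Why: Wittig olefination in which the semistabilised ylide reacts only once because the dial is in excess and the product polyenal is less electrophilic than the dial; the E/Z mixture at the new C11=C12 bond is equilibrated to all-E by catalytic iodine, and no stereocentre is formed.

Step 4
Reactants: 7 (3E,5E)-pseudoionone
Product: 9 methyl (4E,6E)-3,7,11-trimethyldodeca-1,4,6,10-tetraen-3-yl carbonate (racemic at C3), via bromomagnesium alkoxide 8 (not isolated)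
Conditions: CH2=CHMgBr (1.2 equiv), THF, −30 → 0 °C; then ClCO2Me (1.5 equiv), −30 °C → rt; filter through Et3N-deactivated silica, use at once
Reagents that add atoms: vinylmagnesium bromide, C=C[Mg]Br; methyl chloroformate, COC(=O)Cl
Why: 1,2-Grignard addition followed by O-acylation of the alkoxide in the same flask gives the tertiary allylic carbonate without exposing the acid-labile carbinol to work-up; its carbinol centre is racemic and disappears in step 5.

Step 5
Reactants: 6 C25 aldehyde; 9 ψ-C15 allyl carbonate; 10 4-methylbenzenesulfonohydrazide (TsNHNH2)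
Product: 13 (6R)-ε,ψ-carotene (δ-carotene; all-E; CNP0405345.1), via tosylhydrazone 11 (not isolated), via diazoalkane 12 (not isolated)
Conditions: TsNHNH2 10 (1.05 equiv), 1,4-dioxane, 4 Å MS, 50 °C, 1 h; then 9 (1.5 equiv), Pd2(dba)3 (2.5 mol%), P(2-furyl)3 (10 mol%), LiOtBu (2.2 equiv), 70 °C, Ar, dark; then n-heptane, reflux, 2 h, crystallise
Reagents that add atoms: none
Why: Proposed new method: condensation gives tosylhydrazone 11, whose lithium salt loses sulfinate (Bamford–Stevens) to give diazoalkane 12, so the C12′ aldehyde carbon, normally an electrophile, acts as the nucleophile (a traceless acyl-anion-type d1 synthon) towards the electrophilic π-allyl complex formed from 9 and zerovalent palladium; loss of N2 gives a palladium carbene, the allyl group migrates through its unhindered terminus C11′ to the carbene carbon, and β-hydride elimination of the doubly allylic C11′–H forms the C11′=C12′ bond and completes the polyene, with no new stereocentre and C6 (R) far from the reacting site; the closest known reaction type is the zerovalent-palladium-catalysed coupling of allyl halides with N-sulfonylhydrazones to 1,3-dienes (carbene migratory insertion then β-hydride elimination, Barluenga-type), here extended to an allyl carbonate and a polyenal hydrazone, and the final heating in heptane equilibrates 9′Z/11′Z isomers to the all-E product.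

**Compound list**

1 | (R)-α-ionone, (3E)-4-[(1R)-2,6,6-trimethylcyclohex-2-en-1-yl]but-3-en-2-one | CC(=O)/C=C/[C@H]1C(C)=CCCC1(C)C | starting material
2 | (4E)-3-methyl-5-[(1R)-2,6,6-trimethylcyclohex-2-en-1-yl]penta-1,4-dien-3-ol (both C3 epimers) | C=CC(C)(O)/C=C/[C@H]1C(C)=CCCC1(C)C | intermediate
3 | [(2E,4E)-3-methyl-5-[(1R)-2,6,6-trimethylcyclohex-2-en-1-yl]penta-2,4-dien-1-yl]triphenylphosphonium bromide | [Br-].c1ccccc1[P+](c1ccccc1)(c1ccccc1)C/C=C(C)/C=C/[C@H]1C(C)=CCCC1(C)C | intermediate
4 | (2E,4E,6E)-2,7-dimethylocta-2,4,6-trienedial (C10 dialdehyde) | O=C/C(C)=C/C=C/C=C(C)/C=O | starting material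
5 | [(2E,4E)-3-methyl-5-[(1R)-2,6,6-trimethylcyclohex-2-en-1-yl]penta-2,4-dien-1-ylidene]triphenyl-λ5-phosphane (ylide) | C(=P(c1ccccc1)(c1ccccc1)c1ccccc1)/C=C(C)/C=C/[C@H]1C(C)=CCCC1(C)C | intermediate
6 | (2E,4E,6E,8E,10E,12E)-2,7,11-trimethyl-13-[(1R)-2,6,6-trimethylcyclohex-2-en-1-yl]trideca-2,4,6,8,10,12-hexaenal | O=C/C(C)=C/C=C/C=C(C)/C=C/C=C(C)/C=C/[C@H]1C(C)=CCCC1(C)C | intermediate
7 | (3E,5E)-6,10-dimethylundeca-3,5,9-trien-2-one (pseudoionone) | CC(C)=CCC/C(C)=C/C=C/C(C)=O | starting material
8 | bromomagnesium (4E,6E)-3,7,11-trimethyldodeca-1,4,6,10-tetraen-3-olate | CC(C)=CCC/C(C)=C/C=C/C(C)(C=C)O[Mg]Br | intermediate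
9 | methyl (4E,6E)-3,7,11-trimethyldodeca-1,4,6,10-tetraen-3-yl carbonate (racemic) | CC(C)=CCC/C(C)=C/C=C/C(C)(C=C)OC(=O)OC | intermediate
10 | 4-methylbenzenesulfonohydrazide | Cc1ccc(cc1)S(=O)(=O)NN | starting material
11 | N′-[(1E,2E,4E,6E,8E,10E,12E)-2,7,11-trimethyl-13-[(1R)-2,6,6-trimethylcyclohex-2-en-1-yl]trideca-2,4,6,8,10,12-hexaen-1-ylidene]-4-methylbenzenesulfonohydrazide | Cc1ccc(cc1)S(=O)(=O)N/N=C/C(C)=C/C=C/C=C(C)/C=C/C=C(C)/C=C/[C@H]1C(C)=CCCC1(C)C | intermediate
12 | (6R)-6-[(1E,3E,5E,7E,9E,11E)-13-diazo-3,7,12-trimethyltrideca-1,3,5,7,9,11-hexaen-1-yl]-1,5,5-trimethylcyclohex-1-ene | [N-]=[N+]=C/C(C)=C/C=C/C=C(C)/C=C/C=C(C)/C=C/[C@H]1C(C)=CCCC1(C)C | intermediate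
13 | (6R)-ε,ψ-carotene (δ-carotene, all-E) | CC(C)=CCC/C(C)=C/C=C/C(C)=C/C=C/C(C)=C/C=C/C=C(C)/C=C/C=C(C)/C=C/[C@H]1C(C)=CCCC1(C)C | target

**Summary**

Total step count: 5. Longest linear sequence: 4 (steps 1, 2, 3, 5).

**Steps most likely to fail, with fallbacks**

Risk 1 (step 5, the carbene coupling). The hydrazone anion may be N-allylated by the π-allyl complex, diazoalkane 12 may cyclise to a pyrazole, or 9 may simply eliminate to a pentaene. The fallback sets out from 9 and 6 and comes back at 13; it keeps C11′ as the nucleophilic partner but carries it as a sulfone carbanion (Julia–Lythgoe).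
- Carbonate 9 with PhSO2Na and Pd(PPh3)4 (THF/MeOH, rt; Tsuji–Trost sulfonylation, linear product) gives {[(2E,4E,6E)-3,7,11-trimethyldodeca-2,4,6,10-tetraen-1-yl]sulfonyl}benzene F1.
- F1 is lithiated at C11′ (n-BuLi, THF, −78 °C) and added to aldehyde 6; the alkoxide is acetylated in the flask (Ac2O) to give (6R)-11′-(phenylsulfonyl)-11′,12′-dihydro-ε,ψ-caroten-12′-yl acetate F2 (diastereomer mixture).
- Reductive elimination with SmI2/HMPA (THF, −20 °C) removes sulfinate and acetate and forms the C11′=C12′ bond, giving 13 after the same heptane equilibration.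

Risk 2 (step 4, the tertiary bis-allylic carbonate). Compound 9 may ionise, rearrange or eliminate during formation or handling. The fallback sets out from 7 and comes back at 13.
- The Grignard adduct is quenched with aq. NH4Cl and isolated as (4E,6E)-3,7,11-trimethyldodeca-1,4,6,10-tetraen-3-ol F3.
- F3 is converted with PBr3/pyridine (Et2O, −10 °C, SN2′) into the primary bromide (2E,4E,6E)-1-bromo-3,7,11-trimethyldodeca-2,4,6,10-tetraene F4.
- F4 is used at once in place of 9 under the step 5 conditions. Allyl halides are the established electrophiles for this coupling, and LiOtBu takes up the HBr.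

Risk 3 (step 3, mono-olefination of the symmetrical dial). Double Wittig reaction to the C40 ε,ε-product and loss of 3 may dominate. The fallback sets out from 4 and comes back at 6; it desymmetrises the dial before olefination.
- Compound 4 with MeOH (cat. p-TsOH, limited conversion) gives the mono-acetal (2E,4E,6E)-8,8-dimethoxy-2,7-dimethylocta-2,4,6-trienal F5; recovered 4 and bis-acetal are recycled.
- Wittig reaction of F5 with 3 (NaOMe, CH2Cl2/MeOH) gives (6R)-6-[(1E,3E,5E,7E,9E,11E)-13,13-dimethoxy-3,7,12-trimethyltrideca-1,3,5,7,9,11-hexaen-1-yl]-1,5,5-trimethylcyclohex-1-ene F6.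
- Mild hydrolysis (PPTS, acetone/H2O, rt) releases aldehyde 6.

Further compounds
F1 | step 5 | {[(2E,4E,6E)-3,7,11-trimethyldodeca-2,4,6,10-tetraen-1-yl]sulfonyl}benzene | CC(C)=CCC/C(C)=C/C=C/C(C)=C/CS(=O)(=O)c1ccccc1
F2 | step 5 | (6R)-11′-(phenylsulfonyl)-11′,12′-dihydro-ε,ψ-caroten-12′-yl acetate (diastereomer mixture at C11′ and C12′) | CC(C)=CCC/C(C)=C/C=C/C(C)=C/C(S(=O)(=O)c1ccccc1)C(OC(C)=O)/C(C)=C/C=C/C=C(C)/C=C/C=C(C)/C=C/[C@H]1C(C)=CCCC1(C)C
F3 | step 4 | (4E,6E)-3,7,11-trimethyldodeca-1,4,6,10-tetraen-3-ol (racemic) | CC(C)=CCC/C(C)=C/C=C/C(C)(C=C)O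
F4 | step 4 | (2E,4E,6E)-1-bromo-3,7,11-trimethyldodeca-2,4,6,10-tetraene | CC(C)=CCC/C(C)=C/C=C/C(C)=C/CBr
F5 | step 3 | (2E,4E,6E)-8,8-dimethoxy-2,7-dimethylocta-2,4,6-trienal | O=C/C(C)=C/C=C/C=C(C)/C(OC)OC
F6 | step 3 | (6R)-6-[(1E,3E,5E,7E,9E,11E)-13,13-dimethoxy-3,7,12-trimethyltrideca-1,3,5,7,9,11-hexaen-1-yl]-1,5,5-trimethylcyclohex-1-ene | COC(OC)/C(C)=C/C=C/C=C(C)/C=C/C=C(C)/C=C/[C@H]1C(C)=CCCC1(C)C
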